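**Plan**
- Cuts: the C1′–C2′ bond, which leaves a spiro-oxirane on C5/C1′ and a C16 (Z)-alkenyl Grignard reagent; the C7′–C8′ bond behind the chain olefin (acetylide alkylation); C2=C3 is traced back to a cis-diol and C1=O to a carbinol.
- Feature: the tertiary carbinol C5 with its exocyclic methylene C1′ is a masked 1-oxaspiro[2.5]octane, and ring carbons C1–C6 plus C1′ are the seven carbons of shikimic acid (shikimate C5, C4, C3, C2, C1, C6 and the carboxyl carbon).
- Forward: the six-membered ring is that of shikimic acid and is never built; the only ring closed is the oxirane (step 5); the chain is joined by opening it at C1′ (step 10); olefin, ketone and the free C4 hydroxyl are unveiled last.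
- Stereochemistry: C4 and C5 are set together by osmylation of the shikimate olefin anti to the C2/C3 acetonide; the three shikimate stereocentres are then erased (C2/C3 by Corey–Winter olefination, C1 by oxidation); the chain (Z)-olefin comes from Lindlar semihydrogenation.

Key step: step 10

Convention: target numbering is used for every ring intermediate; β is the face of the C1 oxygen, α the face of the C2/C3 oxygens. The target has both C4–OH and C5–OH on the β face, (4R,5S).
Remark: the halide on magnesium is a spectator, and chloride is used because it comes directly from 1-bromo-6-chlorohexane. C1–O is carried as a TBDPS ether and C4–O as a PMB ether, so the acetonide can be removed with acid and the last deprotection is neutral.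

Step 1
Reactants: 1 shikimic acid
Product: 3 methyl 3,4-O-isopropylidene shikimate, via methyl shikimate 2 (not isolated)
Conditions: MeOH, camphorsulfonic acid (cat.), reflux; concentrate; then 2,2-dimethoxypropane, acetone, rt
Reagents that add atoms: methanol, CO; 2,2-dimethoxypropane, COC(C)(C)OC
Why: Fischer esterification followed by acid-catalysed transacetalisation, in which the cis C2/C3 hydroxyls close the cis-fused dioxolane in preference to the trans C1/C2 pair, and no stereocentre is touched.

Step 2
Reactants: 3 methyl 3,4-O-isopropylidene shikimate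
Product: 4 methyl 5-O-(tert-butyldiphenylsilyl)-3,4-O-isopropylidene shikimate (C1–OTBDPS in target numbering)
Conditions: TBDPSCl, imidazole, DMAP (cat.), DMF, rt
Reagents that add atoms: tert-butyl(chloro)diphenylsilane, CC(C)(C)[Si](Cl)(c1ccccc1)c1ccccc1
Why: imidazole-mediated silylation of the only free hydroxyl, the TBDPS ether being chosen because it survives the later acidic removal of the acetonide.

Step 3
Reactants: 4 methyl 5-O-(tert-butyldiphenylsilyl)-3,4-O-isopropylidene shikimate
Product: 5 diol ester (C4–OH β, C5–OH β, C5–CO2Me α, C2/C3 acetonide α, C1–OTBDPS β)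
Conditions: OsO4 (5 mol %), NMO, acetone/H2O (8:1), rt
Reagents that add atoms: osmium tetroxide, O=[Os](=O)(=O)=O; N-methylmorpholine N-oxide, C[N+]1([O-])CCOCC1; water, O
Why: Upjohn dihydroxylation (suprafacial addition of OsO4 with NMO as terminal oxidant) of the enoate from the β face, anti to the allylic C3–O bond and the α-fused dioxolane, sets C4 and C5 together with both hydroxyls β, which is the configuration of the target.

Step 4
Reactants: 5 diol ester
Product: 6 triol (C5–CH2OH α, C5–OH β, C4–OH β)
Conditions: LiBH4, THF, 0 °C → rt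
Reagents that add atoms: none
Why: hydride reduction of the α-hydroxy ester by LiBH4, helped by lithium chelation to the α-hydroxyl, leaves silyl ether and acetonide untouched and changes no stereocentre.

Step 5
Reactants: 6 triol
Product: 8 spiro-epoxy alcohol (oxirane across C5/C1′ with O β and CH2 α; free C4–OH β), via primary tosylate 7 (not isolated)
Conditions: TsCl, pyridine, CH2Cl2, 0 °C → rt; then K2CO3, MeOH, rt
Reagents that add atoms: none
Why: selective sulfonylation of the primary hydroxyl over the hindered secondary and the tertiary ones, then intramolecular Williamson displacement (3-exo-tet) by the C5 alkoxide closes the oxirane with the C5–O bond intact, so C5 keeps its configuration.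

Step 6
Reactants: 8 spiro-epoxy alcohol
Product: 9 C4-O-PMB spiro-epoxide (C1–OTBDPS β, C2/C3 acetonide α, C4–OPMB β, oxirane O β)
Conditions: NaH, 4-methoxybenzyl chloride, Bu4NI (cat.), THF/DMF, 0 °C → rt
Reagents that add atoms: 4-methoxybenzyl chloride, COc1ccc(CCl)cc1
Why: Williamson etherification of the only hydroxyl, whose alkoxide is cis to the oxirane oxygen and therefore cannot reach the backside of C5, so no Payne rearrangement is expected.

Step 7
Reactants: 10 1-decyne; 11 1-bromo-6-chlorohexane
Product: 13 1-chlorohexadec-7-yne, via dec-1-ynyllithium 12 (not isolated)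
Conditions: n-BuLi, THF, −78 → 0 °C; then 11, DMPU, 0 °C → rt
Reagents that add atoms: none
Why: SN2 alkylation of the lithium acetylide, chemoselective for bromide over chloride in the dipolar cosolvent.

Step 8
Reactants: 13 1-chlorohexadec-7-yne
Product: 14 (Z)-1-chlorohexadec-7-ene
Conditions: H2 (1 atm), Pd/CaCO3 poisoned with Pb(OAc)2 (Lindlar catalyst), quinoline, hexane, rt
Reagents that add atoms: none
Why: Lindlar semihydrogenation delivers both hydrogens to one face of the alkyne on the poisoned palladium surface and so gives the (Z)-olefin, while the primary chloride is inert.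

Step 9
Reactants: 14 (Z)-1-chlorohexadec-7-ene
Product: 15 (7Z)-hexadec-7-en-1-ylmagnesium chloride (THF solution, titrated and used directly)
Conditions: Mg turnings, I2 (cat.), THF, reflux
Reagents that add atoms: magnesium, [Mg]
Why: Grignard formation by insertion of magnesium into the primary C–Cl bond, the isolated (Z)-olefin being too remote to cyclise or isomerise.

Step 10
Reactants: 9 C4-O-PMB spiro-epoxide; 15 (7Z)-hexadec-7-en-1-ylmagnesium chloride
Product: 16 chain-complete tertiary alcohol (C5–OH β, C5–(8Z)-heptadec-8-enyl α, C4–OPMB β, C2/C3 acetonide α, C1–OTBDPS β)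
Conditions: 15 (2 equiv), Li2CuCl4 (10 mol %), THF, −30 → 0 °C; then aq NH4Cl
Reagents that add atoms: none
Why: Li2CuCl4 is reduced by the Grignard reagent to a monovalent copper species, and the resulting alkylcuprate attacks the oxirane CH2 (C1′) in SN2 fashion, reductive elimination forging C1′–C2′ and releasing the C5 magnesium alkoxide. The closest known reaction type is the copper-catalysed Grignard opening of 2,2-disubstituted (spiro) oxiranes at the primary carbon. No ring is closed; the three-membered ring is opened and the cyclohexane is untouched. No stereocentre is created, because the C5–O bond is not broken and the configuration fixed by the osmylation is carried through. The step needs regioselectivity for CH2 over the fully substituted C5 and chemoselectivity for substitution over magnesium-halide-promoted rearrangement or chlorohydrin formation; the first is secured by the steric difference between a methylene and a quaternary carbon, the second by copper catalysis at low temperature with slow addition. Capping the C4 hydroxyl as its PMB ether leaves no alkoxide beside the oxirane, so no Grignard reagent is consumed by deprotonation.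

Step 11
Reactants: 16 chain-complete tertiary alcohol
Product: 17 C2,C3-diol (C2–OH α, C3–OH α; C1–OTBDPS, C4–OPMB, C5–OH retained)
Conditions: AcOH/H2O/THF (4:1:1), 50 °C
Reagents that add atoms: none
Why: acid-catalysed acetal hydrolysis, which the PMB ether, the TBDPS ether, the tertiary alcohol and the (Z)-olefin should tolerate in aqueous acetic acid.

Step 12
Reactants: 17 C2,C3-diol
Product: 18 C2,C3-cyclic thiocarbonate
Conditions: 1,1′-thiocarbonyldiimidazole, DMAP (cat.), toluene, 90 °C
Reagents that add atoms: 1,1′-thiocarbonyldiimidazole, S=C(n1ccnc1)n1ccnc1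
Why: the cis-vicinal diol closes the five-membered cyclic thiocarbonate (first stage of the Corey–Winter olefination), while the hindered tertiary C5 hydroxyl should not react.

Step 13
Reactants: 18 C2,C3-cyclic thiocarbonate
Product: 19 cyclohexene (C2=C3; C1–OTBDPS β, C4–OPMB β, C5–OH β)
Conditions: 1,3-dimethyl-2-phenyl-1,3,2-diazaphospholidine (3 equiv), THF, 40 °C
Reagents that add atoms: none
Why: Corey–Winter olefination in the Corey–Hopkins variant, in which thiophilic attack of the phosphorus reagent and stereospecific syn cycloreversion with loss of CO2 give the ring cis-olefin and erase the C2 and C3 stereocentres.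

Step 14
Reactants: 19 cyclohexene
Product: 20 allylic alcohol (C1–OH β, C4–OPMB β, C5–OH β)
Conditions: TBAF, THF, 0 °C → rt
Reagents that add atoms: none
Why: fluoride-induced cleavage of the Si–O bond frees the allylic C1 hydroxyl, while the PMB ether and the tertiary alcohol are inert.

Step 15
Reactants: 20 allylic alcohol
Product: 21 4-O-PMB enone, (4R,5S)-5-hydroxy-4-(4-methoxybenzyloxy)-5-[(8Z)-heptadec-8-enyl]cyclohex-2-en-1-one
Conditions: Dess–Martin periodinane, NaHCO3, CH2Cl2, 0 °C → rt
Reagents that add atoms: none
Why: Dess–Martin oxidation of the only secondary alcohol gives the enone and erases the last shikimate stereocentre, and the buffered, non-basic medium should avoid β-elimination of the C5 hydroxyl.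

Step 16
Reactants: 21 4-O-PMB enone
Product: 22 (4R,5S)-4,5-dihydroxy-5-[(8Z)-heptadec-8-en-1-yl]cyclohex-2-en-1-one (target)
Conditions: DDQ, CH2Cl2/pH 7 phosphate buffer (10:1), 0 °C
Reagents that add atoms: none
Why: oxidative cleavage of the PMB ether by DDQ (hydride abstraction, then hydrolysis of the oxocarbenium ion) at neutral pH releases the C4 hydroxyl without exposing the β-hydroxy enone to acid or base.

**Compound list**
1 | shikimic acid, (3R,4S,5R)-3,4,5-trihydroxycyclohex-1-ene-1-carboxylic acid | O=C(O)C1=C[C@@H](O)[C@@H](O)[C@H](O)C1 | starting material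
2 | methyl shikimate | COC(=O)C1=C[C@@H](O)[C@@H](O)[C@H](O)C1 | intermediate (not isolated)
3 | methyl 3,4-O-isopropylidene shikimate (target numbering: C2/C3 acetonide, free C1–OH) | COC(=O)C1=C[C@@H](OC2(C)C)[C@@H](O2)[C@H](O)C1 | intermediate
4 | methyl 5-O-(tert-butyldiphenylsilyl)-3,4-O-isopropylidene shikimate | COC(=O)C1=C[C@@H](OC2(C)C)[C@@H](O2)[C@H](O[Si](c3ccccc3)(c3ccccc3)C(C)(C)C)C1 | intermediate
5 | diol ester: C4–OH β, C5–OH β, C5–CO2Me α, C2/C3 acetonide α, C1–OTBDPS β | O[C@@H]1[C@H]2OC(C)(C)O[C@H]2[C@H](O[Si](c3ccccc3)(c3ccccc3)C(C)(C)C)C[C@@]1(O)C(=O)OC | intermediate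
6 | triol: C5–CH2OH α, C5–OH β, C4–OH β, C2/C3 acetonide α, C1–OTBDPS β | O[C@@H]1[C@H]2OC(C)(C)O[C@H]2[C@H](O[Si](c3ccccc3)(c3ccccc3)C(C)(C)C)C[C@@]1(O)CO | intermediate
7 | primary tosylate of triol 6 (C1′–OTs) | O[C@@H]1[C@H]2OC(C)(C)O[C@H]2[C@H](O[Si](c3ccccc3)(c3ccccc3)C(C)(C)C)C[C@@]1(O)COS(=O)(=O)c4ccc(C)cc4 | intermediate (not isolated)
8 | spiro-epoxy alcohol: oxirane across C5/C1′ (O β, CH2 α), free C4–OH β, C2/C3 acetonide α, C1–OTBDPS β | O[C@@H]1[C@H]2OC(C)(C)O[C@H]2[C@H](O[Si](c3ccccc3)(c3ccccc3)C(C)(C)C)C[C@@]12CO2 | intermediate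
9 | C4-O-PMB spiro-epoxide (precursor of the key step) | COc1ccc(CO[C@@H]2[C@H]3OC(C)(C)O[C@H]3[C@H](O[Si](c4ccccc4)(c4ccccc4)C(C)(C)C)C[C@@]25CO5)cc1 | intermediate
10 | 1-decyne | CCCCCCCCC#C | starting material
11 | 1-bromo-6-chlorohexane | ClCCCCCCBr | starting material
12 | dec-1-yn-1-yllithium | [Li]C#CCCCCCCCC | intermediate (not isolated)
13 | 1-chlorohexadec-7-yne | CCCCCCCCC#CCCCCCCCl | intermediate
14 | (Z)-1-chlorohexadec-7-ene | CCCCCCCC/C=C\CCCCCCCl | intermediate
15 | (7Z)-hexadec-7-en-1-ylmagnesium chloride | CCCCCCCC/C=C\CCCCCC[Mg]Cl | intermediate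
16 | chain-complete tertiary alcohol: C5–OH β, C5–(8Z)-heptadec-8-enyl α, C4–OPMB β, C2/C3 acetonide α, C1–OTBDPS β (product of the key step) | COc1ccc(CO[C@@H]2[C@H]3OC(C)(C)O[C@H]3[C@H](O[Si](c4ccccc4)(c4ccccc4)C(C)(C)C)C[C@@]2(O)CCCCCCC/C=C\CCCCCCCC)cc1 | intermediate
17 | C2,C3-diol (both α); C1–OTBDPS β, C4–OPMB β, C5–OH β | COc1ccc(CO[C@@H]2[C@@H](O)[C@@H](O)[C@H](O[Si](c3ccccc3)(c3ccccc3)C(C)(C)C)C[C@@]2(O)CCCCCCC/C=C\CCCCCCCC)cc1 | intermediate
18 | C2,C3-cyclic thiocarbonate of 17 | COc1ccc(CO[C@@H]2[C@H]3OC(=S)O[C@H]3[C@H](O[Si](c4ccccc4)(c4ccccc4)C(C)(C)C)C[C@@]2(O)CCCCCCC/C=C\CCCCCCCC)cc1 | intermediate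
19 | cyclohexene: C2=C3, C1–OTBDPS β, C4–OPMB β, C5–OH β | COc1ccc(CO[C@@H]2C=C[C@H](O[Si](c3ccccc3)(c3ccccc3)C(C)(C)C)C[C@@]2(O)CCCCCCC/C=C\CCCCCCCC)cc1 | intermediate
20 | allylic alcohol: C1–OH β, C4–OPMB β, C5–OH β | COc1ccc(CO[C@@H]2C=C[C@H](O)C[C@@]2(O)CCCCCCC/C=C\CCCCCCCC)cc1 | intermediate
21 | 4-O-PMB enone | COc1ccc(CO[C@@H]2C=CC(=O)C[C@@]2(O)CCCCCCC/C=C\CCCCCCCC)cc1 | intermediate
22 | (4R,5S)-4,5-dihydroxy-5-[(8Z)-heptadec-8-en-1-yl]cyclohex-2-en-1-one | CCCCCCCC/C=C\CCCCCCC[C@]1(O)CC(=O)C=C[C@H]1O | target

**Step count**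
Total: 16 steps. Longest linear sequence: 13 steps (steps 1–6 and 10–16, from shikimic acid); the chain branch is steps 7–9.

**Steps most likely to fail**

Step 10. Substitution at the neopentyl-type CH2 may be slow enough that magnesium-halide chemistry (chloride opening of the oxirane, or its rearrangement to an aldehyde that then adds the Grignard reagent) outruns the copper-mediated coupling. The fallback reverses the polarity at C1′ and forms the same C1′–C2′ bond by sulfone alkylation. It sets out from 9: PhSNa in DMF opens the oxirane at CH2 to the β-hydroxy sulfide F1, and mCPBA oxidises this to the β-hydroxy sulfone F2. In parallel, chloride 14 is converted by Finkelstein exchange (NaI, acetone, reflux) into (Z)-1-iodohexadec-7-ene F3. The dianion of F2 (n-BuLi, 2 equiv, THF/DMPU, −78 °C) is alkylated with F3 to the C1′-alkylated sulfone F4 (mixture of C1′ epimers, of no consequence). Reductive desulfonylation (Mg, MeOH) comes back to the route at 16.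

Step 16. The benzylic oxocarbenium ion formed from the PMB ether may be captured by the neighbouring cis C5 hydroxyl instead of water, and prolonged exposure may dehydrate the β-hydroxy enone towards an aromatic product. The fallback makes the capture deliberate. From 21, DDQ under anhydrous conditions (4 Å molecular sieves, CH2Cl2, 0 °C) should give the cyclic p-methoxybenzylidene acetal F5 across the C4/C5 oxygens. Brief hydrolysis in aqueous acetic acid at room temperature then releases the diol and comes back to the route at 22.

Step 3. The trisubstituted, electron-poor enoate may be osmylated slowly, giving incomplete conversion or eroded facial selectivity. The fallback changes the order of reduction and oxidation. From 4, i-Bu2AlH (CH2Cl2, −78 °C) reduces the ester to the allylic alcohol F6. Its more electron-rich olefin is then dihydroxylated (OsO4 cat., NMO, acetone/H2O) from the same β face, anti to the acetonide, and the sequence comes back to the route at triol 6.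

**Further compounds**
F1 | step 10 | β-hydroxy sulfide: C5–OH β, C5–CH2SPh α, otherwise as 9 | COc1ccc(CO[C@@H]2[C@H]3OC(C)(C)O[C@H]3[C@H](O[Si](c4ccccc4)(c4ccccc4)C(C)(C)C)C[C@@]2(O)CSc5ccccc5)cc1
F2 | step 10 | β-hydroxy sulfone: C5–CH2SO2Ph α | COc1ccc(CO[C@@H]2[C@H]3OC(C)(C)O[C@H]3[C@H](O[Si](c4ccccc4)(c4ccccc4)C(C)(C)C)C[C@@]2(O)CS(=O)(=O)c5ccccc5)cc1
F3 | step 10 | (Z)-1-iodohexadec-7-ene | CCCCCCCC/C=C\CCCCCCI
F4 | step 10 | C1′-alkylated sulfone (C1′ epimers): 16 carrying PhSO2 at C1′ | COc1ccc(CO[C@@H]2[C@H]3OC(C)(C)O[C@H]3[C@H](O[Si](c4ccccc4)(c4ccccc4)C(C)(C)C)C[C@@]2(O)C(CCCCCC/C=C\CCCCCCCC)S(=O)(=O)c5ccccc5)cc1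
F5 | step 16 | C4,C5-O-(4-methoxybenzylidene) acetal of the target (acetal carbon unassigned) | COc1ccc(cc1)C1O[C@@H]2C=CC(=O)C[C@]2(CCCCCCC/C=C\CCCCCCCC)O1
F6 | step 3 | allylic alcohol: 4 with CH2OH in place of CO2Me | OCC1=C[C@@H](OC2(C)C)[C@@H](O2)[C@H](O[Si](c3ccccc3)(c3ccccc3)C(C)(C)C)C1
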